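## The problem

Manassantin A (21) is a C2-symmetric dineolignan. A central oxolane (O1, C2 to C5) carries a 3-methoxy-4-oxyphenyl ring at C2 (ring A) and at C5 (ring B) and a methyl group at C3 and at C4. The para oxygen of each ring is etherified by C8 of a 1-(3,4-dimethoxyphenyl)-1-hydroxypropan-2-yl chain (C7 carbinol, C8 methyl-bearing carbon, primed in the second half).

No rings are fused. Five rings must be joined through one oxolane and two aryl alkyl ether bonds, and eight stereocentres must be set: 2S,3R,4R,5S in the ring (2,3-cis, 3,4-trans, 4,5-cis) and 7R,8R (threo) in each chain. The cis,trans,cis ring is the least stable member of the 3,4-trans family, because each aryl group stands beside a cis methyl group, so C2 and C5 have to be set kinetically.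

C2–O1 and C5–O1 are benzylic bonds para to an oxygen donor. Acids open them to quinone-methide-like cations that reclose trans, hot base can do the same from a free phenoxide, and hydrogenolysis can cleave them.

Within the ring the centres can be chained: C4 and C5 arise together, C4 then fixes the enolisable C3 thermodynamically, and C3 to C5 together steer the last bond at C2. The chain centres are too far from the core to feel it. C8 must therefore be brought in enantiopure, and C7 can be derived from C8 by 1,2-induction. At the ketone stage C8 is enolisable and tolerates only mild base.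

The feature that opens the key step is that O1, C2, C3, C4 and C5 with both methyl groups and ring B are the atoms of the γ-aryl-α,β-dimethyl-γ-butyrolactone 5. This lactone is the sum of tiglic aldehyde 3 (C2 to C4 and both methyls) and a ring-B benzaldehyde 2 (C5 and O1), provided that C4 of the enal can be made nucleophilic.

## Retrosynthesis

**C7–H and C7'–H (21 to 20).** The last operation should create as little as possible, so the two carbinol C–H bonds are cut first and 21 is traced to diketone 20. Bringing in each chain with C7 already at the alcohol level would make the ether formation at C8 a substitution at an unactivated, β-oxygenated secondary carbon. The carbonyl group instead activates C8 and afterwards receives the 1,2-induction. Compound 20 has six stereocentres in place of eight. The forward reduction must follow the polar Felkin–Anh course on both halves, which calls for a hydride source without a chelating cation.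

**C8–O and C8'–O (20 to 13 and 19).** The two C8–O(aryl) bonds are cut next, giving bisphenol 13 and two equivalents of the α-sulfonyloxy ketone 19. Cutting on the other side of the oxygen would require arylation of an alcohol by an electron-rich arene. A racemic α-halo ketone as electrophile would scatter C8 and C8' over three diastereomers. An enantiopure sulfonate displaced with inversion avoids both problems. The 42-carbon target falls into a 20-carbon core and two identical 11-carbon ketone units, and the symmetry lets one operation serve both ends. The forward reaction has to be a clean SN2 process under a base mild enough to leave C8 of 19 and 20 alone.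

**The chain unit (19 to 14 and 16).** Sulfonate 19 comes from hydroxy ketone 18 by O-sulfonylation. Compound 18 is cut at the C7–aryl bond into the lactic Weinreb amide 15 and Grignard reagent 17 (from bromide 16), and 15 is made from ethyl (S)-lactate 14. Asymmetric oxidation of a propiophenone enol derivative would also reach 18, but the chiral pool gives C8 in known configuration and full purity for the same number of steps. Inversion in the ether formation turns the natural (S) series into the required 8R. The forward steps must neither touch the C8–O bond nor enolise the ketone.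

**Protecting groups and C2–ring A (13 to 7 and 11).** Bisphenol 13 is the deprotected form of 12, in which ring A bears a silyl ether and ring B an arenesulfonate. Hydroxide removes both in one operation, without acid and without hydrogenolysis. In 12 the C2–ring A bond is cut. This leads to the 2-sulfonyl oxolane 7, a stored C2 oxocarbenium ion, and arylzinc bromide 11 (from 8 through 9 and 10).

The reverse order (aryl addition at the lactone stage, then hydride delivery to a 2-aryl oxocarbenium ion) is one step shorter, but it has three drawbacks:
- it needs a strong boron Lewis acid;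
- it passes through a cation whose oxygen is an excellent leaving group for benzylic C5;
- it asks hydride to enter from the face that ring B and the C4 methyl occupy.

With the aryl group as the incoming nucleophile, the 2,3-cis product results from attack on the open face under a mild zinc Lewis acid. The cut removes one aryl ring and one stereocentre.

**C2 substituent changes (7 to 5).** Sulfone 7 is traced through lactol 6 to lactone 5 by two exchanges at C2, and no skeletal bond is involved. The lactone is the stable, purifiable carrier of C3, C4 and C5. The forward steps need a reduction that stops at the lactol and an acid-mediated exchange that does not ionise C5.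

**C4–C5 and O1–C2 (5 to 2 and 3).** Lactone 5 is cut into aldehyde 2 and tiglic aldehyde 3. Stepwise aldol or crotylation, homologation and methylation sequences reach the same lactone, but they need four or more steps and a stoichiometric chiral controller. The double cut uses every carbon of two cheap aldehydes and leaves the overall oxidation level unchanged. It makes one ring, two skeletal bonds and three stereocentres in one catalytic operation.

The cut requires polarity inversion at C4, which a carbene catalyst provides through the homoenolate. The known soft spots are slow reaction of α-branched enals, poor acceptor quality of alkoxy-substituted benzaldehydes and modest enantiocontrol. They are addressed within the same disconnection: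
- the sulfonate on ring B turns a sluggish acceptor into an activated one;
- an N-mesityl triazolylidene with a titanium alkoxide co-catalyst supplies rate and organisation;
- C3 is left to thermodynamic correction by the amine base.

**Protected monomers (2 to 1, 9 to 8).** Aldehyde 2 is the tosylate of vanillin 1, and bromide 9 is the silyl ether of 4-bromo-2-methoxyphenol 8. Each is one step from a commercial phenol.

## Roads not taken

Alternative 1: The cut removes both C–aryl bonds of the oxolane at once. It leads to the bis-sulfone A2 and two equivalents of arylzinc bromide A3, which already holds a complete silyl-protected chain. In the forward step a zinc Lewis acid ionises A2 twice and A3 captures both oxocarbenium ions to give A1, which needs only desilylation.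
- *Merits:* Convergence is maximal and the symmetry is fully used. All four chain stereocentres are secured and purified on a small fragment, and there is no ketone-stage C8 on the valuable core. In steps after the coupling it is better than the chosen plan, and it is probably shorter in the longest line.
- *Weak points:* A2 must come from the enantiopure dialdehyde A4, which is epimerisable and itself needs an auxiliary-based synthesis. The first capture meets a cation with a sulfonyl group of undefined configuration at C5 instead of an aryl group, so the resident controller is missing. Two-fold loss of sulfinic acid with aromatisation of the ring is a strong competing drain. A multistep zinc reagent also has to be used in excess.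
- *Comparison:* The chosen plan uses the same displacement only once (step 6), where ring B and the C4 methyl direct it. It sets against the higher convergence a catalytic origin of the core stereocentres from two commodity aldehydes.

Alternative 2: The cut removes C3–C4, C2–O1 and C5–O1 and leads to two molecules of the propenylarene A6 that carries the finished, acetylated chain. Anodic oxidation in wet acetonitrile would couple two radical cations at their β-carbons, and water would bridge the two benzylic cations to give A5.
- *Merits:* The step is biomimetic, forms three bonds and four stereocentres from one monomer, and is the shortest conceivable route. The chosen plan cannot match this brevity.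
- *Weak points:* The β,β-coupling has no element that distinguishes threo from erythro or one enantiomeric core from the other, since the chain stereocentres are remote. The ring closure proceeds through free benzylic cations, which favour aryl trans to methyl, whereas the target has the least stable array. Non-phenolic propenylarenes also divert to cyclobutane and aryltetralin dimers. The acid generated at the anode would epimerise any cis isomer formed.
- *Comparison:* The chosen plan is longer, but each ring stereocentre is assigned to a defined control element.

Alternative 3: The cut is O1–C5 of the dihydrofuran A7. It leads to the aryl cyclopropyl ketone A8, whose ring-B aryl and neighbouring methyl group are trans. A Lewis acid would break the bond between the acyl-bearing and the benzylic carbon while the ketone oxygen attacks the benzylic carbon with inversion.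
- *Merits:* The contra-thermodynamic 4,5-cis relation follows from stereospecificity, which is stronger in principle than the diastereoselectivity on which step 2 depends. The tosylate on ring B tempers cation character, the same device used here.
- *Weak points:* Ring opening needs donor ability at the benzylic carbon while inversion forbids a free cation, so the window is narrow. A8 has a fully substituted acyl carbon and would need an α-methyl diazo ketone carbenoid, which is prone to hydride shift. After the key step, C2 and C3 are still missing. Syn hydrogenation of the tetrasubstituted enol ether would have to come from the face occupied by the C4 methyl and ring B; addition from the open face sets both centres with the wrong sense relative to C4. It also endangers the benzyl ether and the benzylic C–O bonds.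
- *Comparison:* The chosen plan fixes three ring centres in its key step and leaves only C2, which is set by attack on the open face.

Key step: step 2

Assumption: the sense of induction of the triazolylidene with an α,β-dialkyl enal cannot be derived with certainty from a model. Both enantiomers of the salt are commercial, and the one that proves to deliver lactone 5 in the drawn configuration is taken.

## Steps

Step 1
Reactants: 1 vanillin (4-hydroxy-3-methoxybenzaldehyde)
Product: 2 4-formyl-2-methoxyphenyl 4-methylbenzenesulfonate (O-tosylvanillin)
Conditions: TsCl, Et3N, 4-(dimethylamino)pyridine (cat.), CH2Cl2, 0 °C to rt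
Reagents that add atoms: 4-toluenesulfonyl chloride, Cc1ccc(S(=O)(=O)Cl)cc1
Why: Standard O-sulfonylation of a phenol with no stereocentre involved. The sulfonate replaces a donating para oxygen by a withdrawing one, which raises the acceptor quality of the formyl group for step 2 and later holds back ionisation of the C5–O1 bond.

Step 2
Reactants: 2 4-formyl-2-methoxyphenyl 4-methylbenzenesulfonate; 3 (E)-2-methylbut-2-enal (tiglic aldehyde)
Product: 5 (3R,4R,5S)-5-[3-methoxy-4-(tosyloxy)phenyl]-3,4-dimethyldihydrofuran-2(3H)-one, via all-cis C3 epimer 4 (not isolated)
Conditions: 3 (3 equiv), cis-2-mesityl-5a,10b-dihydro-4H,6H-indeno[2,1-b][1,2,4]triazolo[4,3-d][1,4]oxazin-2-ium chloride (15 mol %, the enantiomer that delivers 4R,5S), 1,8-diazabicyclo[5.4.0]undec-7-ene (DBU, 15 mol %), Ti(Oi-Pr)4 (20 mol %), 4 Å MS, CH2Cl2, 25 to 40 °C; then DBU (1 equiv), toluene, 80 °C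
Reagents that add atoms: none
Why: The triazolylidene adds to the formyl carbon of 3 (the N-mesityl group makes this addition effectively irreversible, which matters for an α-branched enal), and proton transfer gives the extended Breslow intermediate, a homoenolate whose β-carbon (future C4) attacks the titanium-bound formyl carbon of 2 (future C5) and forms C4–C5. Protonation at C3 converts the resulting enol into an acyl azolium, which the new C5 alkoxide captures by 5-exo-trig addition–elimination; this forms O1–C2, closes the lactone and releases the carbene. The closest known reaction type is the carbene-catalysed homoenolate (3+2) annulation of enals with aryl aldehydes to cis-γ-butyrolactones, in its Lewis-acid-assisted enantioselective form. C4 and C5 are set in the C–C bond-forming event: the titanium alkoxide ties enol oxygen and aldehyde oxygen into a compact array that places ring B and the C4 methyl cis, and the indane wall of the carbene leaves one face of the homoenolate open, which fixes the absolute sense (4R,5S). C3 is first set by a protonation of uncertain selectivity, so part of the material appears as 4; the amine base then equilibrates the lactone α-centre, and the C4 methyl drives it to the 3,4-trans isomer 5 because the alternative is the crowded all-cis lactone. The step needs cross-selectivity over benzoin formation, enal self-annulation and β-protonation: 2 has no α-hydrogen and its sulfonate makes the formyl group a better acceptor than an alkoxy-substituted one, benzoin formation is reversible, 3 is a poor acceptor (conjugated and α-branched), and no protic additive is present.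

Step 3
Reactants: 5 (3R,4R,5S)-5-[3-methoxy-4-(tosyloxy)phenyl]-3,4-dimethyldihydrofuran-2(3H)-one
Product: 6 (3R,4R,5S)-5-[3-methoxy-4-(tosyloxy)phenyl]-3,4-dimethyloxolan-2-ol (anomeric mixture)
Conditions: i-Bu2AlH (1.1 equiv), CH2Cl2, −78 °C; aq. potassium sodium tartrate
Reagents that add atoms: none
Why: Partial reduction of a γ-lactone stops at the aluminium hemiacetal at low temperature, and the aryl sulfonate is inert under these conditions. C2 forms as an anomeric mixture, which is of no consequence because it is ionised in step 6.

Step 4
Reactants: 6 (3R,4R,5S)-5-[3-methoxy-4-(tosyloxy)phenyl]-3,4-dimethyloxolan-2-ol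
Product: 7 (3R,4R,5S)-5-[3-methoxy-4-(tosyloxy)phenyl]-3,4-dimethyl-2-(phenylsulfonyl)oxolane (anomeric mixture)
Conditions: PhSO2H, CaCl2, CH2Cl2, 0 °C to rt
Reagents that add atoms: benzenesulfinic acid, O=S(O)c1ccccc1
Why: Acid-mediated exchange of an anomeric hydroxyl for sulfinate (S-alkylation of the sulfinic acid by the transient oxocarbenium ion) is the standard entry to 2-sulfonyl cyclic ethers, with CaCl2 binding the water. The sulfonate on ring B keeps benzylic C5 from ionising under the acid, and C3 to C5 are untouched.

Step 5
Reactants: 8 4-bromo-2-methoxyphenol
Product: 9 (4-bromo-2-methoxyphenoxy)(tert-butyl)dimethylsilane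
Conditions: TBSCl, imidazole, DMF, rt
Reagents that add atoms: tert-butyldimethylsilyl chloride, CC(C)(C)[Si](C)(C)Cl
Why: Routine silylation of a phenol. The silyl ether survives bromine–lithium exchange at low temperature and falls under the same hydroxide treatment as the sulfonate in step 7.

Step 6
Reactants: 9 (4-bromo-2-methoxyphenoxy)(tert-butyl)dimethylsilane; 7 (3R,4R,5S)-5-[3-methoxy-4-(tosyloxy)phenyl]-3,4-dimethyl-2-(phenylsulfonyl)oxolane
Product: 12 (2S,3R,4R,5S)-2-[4-(tert-butyldimethylsilyloxy)-3-methoxyphenyl]-5-[3-methoxy-4-(tosyloxy)phenyl]-3,4-dimethyloxolane, via aryllithium 10 (not isolated), via arylzinc bromide 11 (not isolated)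
Conditions: 9 (2.5 equiv), n-BuLi, THF, −78 °C; ZnBr2, −78 °C to rt; then 7, THF, rt
Reagents that add atoms: none
Why: Bromine–lithium exchange and transmetalation give a mild aryl nucleophile, and the zinc halide ionises the 2-sulfonyl ether to the C2 oxocarbenium ion (arylzinc substitution of 2-sulfonyl cyclic ethers, a known reaction type). In the envelope with both methyl groups pseudo-equatorial the C4 flap points to the face of the C3 methyl, so inside attack, which is also the approach opposite to ring B and the C4 methyl, puts ring A cis to the C3 methyl and sets C2 as S. The zinc Lewis acid is too weak to open C5–O1, all the more as ring B carries the sulfonate.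

Step 7
Reactants: 12 (2S,3R,4R,5S)-2-[4-(tert-butyldimethylsilyloxy)-3-methoxyphenyl]-5-[3-methoxy-4-(tosyloxy)phenyl]-3,4-dimethyloxolane
Product: 13 4,4'-[(2S,3R,4R,5S)-3,4-dimethyloxolane-2,5-diyl]bis(2-methoxyphenol)
Conditions: KOH (10 equiv), 1,4-dioxane/H2O, 70 °C, Ar; then 1 M HCl to pH 5
Reagents that add atoms: none
Why: Hydroxide attacks silicon of the aryl silyl ether and sulfur of the aryl sulfonate (Si–O and S–O cleavage), so both aryl C–O bonds and the four ring stereocentres stay untouched and neither acid nor hydrogenolysis is needed. Aqueous dioxane in place of an alcohol avoids an alkyl tosylate that could alkylate the phenoxide.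

Step 8
Reactants: 14 ethyl (S)-lactate
Product: 15 (S)-2-hydroxy-N-methoxy-N-methylpropanamide
Conditions: MeNH(OMe)·HCl, i-PrMgCl, THF, −20 to 0 °C
Reagents that add atoms: N,O-dimethylhydroxylamine hydrochloride, CNOC.Cl
Why: Aminolysis of an ester by the magnesium amide of N,O-dimethylhydroxylamine (Weinreb amide synthesis). The hydroxyl is present as its magnesium alkoxide, which suppresses enolisation, so C8 keeps the S configuration.

Step 9
Reactants: 16 4-bromo-1,2-dimethoxybenzene; 15 (S)-2-hydroxy-N-methoxy-N-methylpropanamide
Product: 18 (S)-1-(3,4-dimethoxyphenyl)-2-hydroxypropan-1-one, via 3,4-dimethoxyphenylmagnesium bromide 17 (not isolated)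
Conditions: 16 (2.5 equiv), Mg, THF, rt to 40 °C; then 15, 0 °C; cold aq. citric acid
Reagents that add atoms: none
Why: Grignard addition to a Weinreb amide: the first equivalent deprotonates the hydroxyl and the second adds to give the chelated tetrahedral intermediate, which resists over-addition and enolisation. It collapses only on the cold acidic quench, so the S centre is retained.

Step 10
Reactants: 18 (S)-1-(3,4-dimethoxyphenyl)-2-hydroxypropan-1-one
Product: 19 (S)-1-(3,4-dimethoxyphenyl)-1-oxopropan-2-yl 4-methylbenzenesulfonate
Conditions: TsCl, Et3N, 4-(dimethylamino)pyridine (cat.), CH2Cl2, 0 °C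
Reagents that add atoms: 4-toluenesulfonyl chloride, Cc1ccc(S(=O)(=O)Cl)cc1
Why: O-sulfonylation leaves the C8–O bond intact and therefore proceeds with retention. Low temperature and short contact with the amine limit enolisation of the ketone.

Step 11
Reactants: 13 4,4'-[(2S,3R,4R,5S)-3,4-dimethyloxolane-2,5-diyl]bis(2-methoxyphenol); 19 (S)-1-(3,4-dimethoxyphenyl)-1-oxopropan-2-yl 4-methylbenzenesulfonate (2.4 equiv)
Product: 20 (2R,2'R)-2,2'-{[(2S,3R,4R,5S)-3,4-dimethyloxolane-2,5-diyl]bis[(2-methoxy-4,1-phenylene)oxy]}bis[1-(3,4-dimethoxyphenyl)propan-1-one]
Conditions: Cs2CO3 (2.4 equiv), MeCN, 0 °C to rt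
Reagents that add atoms: none
Why: Two-fold Williamson-type SN2 displacement of an α-keto sulfonate by phenoxide with inversion, which turns S in 19 into 8R and 8'R. The adjacent carbonyl accelerates the substitution enough for a weak base at or below room temperature, and the two ends react independently.

Step 12
Reactants: 20 (2R,2'R)-2,2'-{[(2S,3R,4R,5S)-3,4-dimethyloxolane-2,5-diyl]bis[(2-methoxy-4,1-phenylene)oxy]}bis[1-(3,4-dimethoxyphenyl)propan-1-one]
Product: 21 manassantin A
Conditions: Amberlite IRA-400 in the BH4− form (polymer-bound quaternary ammonium borohydride), MeOH, 0 °C to rt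
Reagents that add atoms: none
Why: Borohydride reduction of an α-aryloxy ketone under polar Felkin–Anh control: without a coordinating metal cation no chelate between carbonyl and aryloxy oxygen can form. The C8–OAr bond therefore stands perpendicular to the carbonyl and hydride enters anti to it past the C8 hydrogen. This converts 8R into 7R,8R (threo) at both ends and leaves the oxolane untouched.

## Compound list

1 | vanillin | COc1cc(C=O)ccc1O | starting material
2 | 4-formyl-2-methoxyphenyl 4-methylbenzenesulfonate | COc1cc(C=O)ccc1OS(=O)(=O)c2ccc(C)cc2 | intermediate
3 | (E)-2-methylbut-2-enal (tiglic aldehyde) | C/C=C(\C)C=O | starting material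
4 | (3S,4R,5S)-5-[3-methoxy-4-(tosyloxy)phenyl]-3,4-dimethyldihydrofuran-2(3H)-one (all-cis C3 epimer) | O=C1O[C@H](c2ccc(OS(=O)(=O)c3ccc(C)cc3)c(OC)c2)[C@H](C)[C@@H]1C | intermediate
5 | (3R,4R,5S)-5-[3-methoxy-4-(tosyloxy)phenyl]-3,4-dimethyldihydrofuran-2(3H)-one | O=C1O[C@H](c2ccc(OS(=O)(=O)c3ccc(C)cc3)c(OC)c2)[C@H](C)[C@H]1C | intermediate
6 | (3R,4R,5S)-5-[3-methoxy-4-(tosyloxy)phenyl]-3,4-dimethyloxolan-2-ol (anomeric mixture) | OC1O[C@H](c2ccc(OS(=O)(=O)c3ccc(C)cc3)c(OC)c2)[C@H](C)[C@H]1C | intermediate
7 | (3R,4R,5S)-5-[3-methoxy-4-(tosyloxy)phenyl]-3,4-dimethyl-2-(phenylsulfonyl)oxolane (anomeric mixture) | O=S(=O)(c1ccccc1)C1O[C@H](c2ccc(OS(=O)(=O)c3ccc(C)cc3)c(OC)c2)[C@H](C)[C@H]1C | intermediate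
8 | 4-bromo-2-methoxyphenol | COc1cc(Br)ccc1O | starting material
9 | (4-bromo-2-methoxyphenoxy)(tert-butyl)dimethylsilane | COc1cc(Br)ccc1O[Si](C)(C)C(C)(C)C | intermediate
10 | [4-(tert-butyldimethylsilyloxy)-3-methoxyphenyl]lithium | COc1cc([Li])ccc1O[Si](C)(C)C(C)(C)C | intermediate
11 | [4-(tert-butyldimethylsilyloxy)-3-methoxyphenyl]zinc bromide | COc1cc([Zn]Br)ccc1O[Si](C)(C)C(C)(C)C | intermediate
12 | (2S,3R,4R,5S)-2-[4-(tert-butyldimethylsilyloxy)-3-methoxyphenyl]-5-[3-methoxy-4-(tosyloxy)phenyl]-3,4-dimethyloxolane | COc1cc([C@H]2O[C@H](c3ccc(OS(=O)(=O)c4ccc(C)cc4)c(OC)c3)[C@H](C)[C@H]2C)ccc1O[Si](C)(C)C(C)(C)C | intermediate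
13 | 4,4'-[(2S,3R,4R,5S)-3,4-dimethyloxolane-2,5-diyl]bis(2-methoxyphenol) | COc1cc([C@H]2O[C@H](c3ccc(O)c(OC)c3)[C@H](C)[C@H]2C)ccc1O | intermediate
14 | ethyl (S)-lactate | C[C@H](O)C(=O)OCC | starting material
15 | (S)-2-hydroxy-N-methoxy-N-methylpropanamide | C[C@H](O)C(=O)N(C)OC | intermediate
16 | 4-bromo-1,2-dimethoxybenzene | COc1ccc(Br)cc1OC | starting material
17 | 3,4-dimethoxyphenylmagnesium bromide | COc1ccc([Mg]Br)cc1OC | intermediate
18 | (S)-1-(3,4-dimethoxyphenyl)-2-hydroxypropan-1-one | C[C@H](O)C(=O)c1ccc(OC)c(OC)c1 | intermediate
19 | (S)-1-(3,4-dimethoxyphenyl)-1-oxopropan-2-yl 4-methylbenzenesulfonate | C[C@H](OS(=O)(=O)c1ccc(C)cc1)C(=O)c2ccc(OC)c(OC)c2 | intermediate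
20 | (2R,2'R)-2,2'-{[(2S,3R,4R,5S)-3,4-dimethyloxolane-2,5-diyl]bis[(2-methoxy-4,1-phenylene)oxy]}bis[1-(3,4-dimethoxyphenyl)propan-1-one] | COc1ccc(C(=O)[C@@H](C)Oc2ccc([C@H]3O[C@H](c4ccc(O[C@H](C)C(=O)c5ccc(OC)c(OC)c5)c(OC)c4)[C@H](C)[C@H]3C)cc2OC)cc1OC | intermediate
21 | manassantin A | COc1ccc([C@@H](O)[C@@H](C)Oc2ccc([C@H]3O[C@H](c4ccc(O[C@H](C)[C@H](O)c5ccc(OC)c(OC)c5)c(OC)c4)[C@H](C)[C@H]3C)cc2OC)cc1OC | target

## Step count and least certain steps

Total: 12 steps. Longest linear sequence: 8 steps from vanillin (steps 1, 2, 3, 4, 6, 7, 11, 12).

**Step 2 (key step).**
- *Risk:* The most likely failure is slow formation of the Breslow intermediate from the α-branched enal. Reversible benzoin formation, β-protonation of the homoenolate and γ-deprotonation of 3 by the amine would then consume catalyst time and material. Beyond that, cis/trans selectivity and enantiofacial selectivity may be insufficient for a β-alkyl enal. The arenesulfonate raises the chance of a crystalline lactone that could be upgraded by recrystallisation.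
- *Fallback (from 2 back to 5, known chemistry):*
  1. Brown crotylboration of 2 with the (Z)-crotyldiisopinocampheylborane derived from (+)-α-pinene should give the syn homoallylic alcohol F1.
  2. Hydroboration with 9-borabicyclo[3.3.1]nonane and alkaline H2O2 gives the 1,4-diol F2.
  3. Oxidative lactonisation with 2,2,6,6-tetramethylpiperidine-1-oxyl (cat.) and PhI(OAc)2 gives the 4,5-cis lactone F3.
  4. Enolate methylation (LiN(SiMe3)2, MeI, THF, −78 °C) anti to the C4 methyl returns to 5.

**Step 6.**
- *Risk:* Facial selectivity may be poor if the envelope with pseudo-axial methyl groups takes part. Loss of sulfinic acid from the oxocarbenium ion to an enol ether competes with a slow capture.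
- *Fallback (from 5 back to 12):* The fallback reverses the order in which aryl and hydrogen arrive at C2, which is stereocomplementary. It applies if nucleophiles turn out to prefer the face anti to the C3 methyl. Aryllithium 10 is added to lactone 5 at −78 °C to give the hemiketal F4. Ionic reduction with Et3SiH and BF3·OEt2 at −78 °C, with hydride anti to the C3 methyl, returns to 12. The sulfonate on ring B is what makes the boron Lewis acid tolerable at C5.

**Step 7.**
- *Risk:* The hindered aryl sulfonate may hydrolyse too slowly at a safe temperature. Forcing conditions invite phenoxide-assisted opening of the benzylic C–O bonds and epimerisation at C2 or C5.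
- *Fallback (from 12 back to 13):* Hydrolysis is replaced by two mild, mechanistically different cleavages. Bu4NF in THF at 0 °C gives the monophenol tosylate F5. Reductive S–O cleavage with Mg in MeOH at rt returns to 13.

**Step 11.**
- *Risk:* Base-mediated enolisation of 19 or of the product would erode C8, and the error is doubled by the two ends. Incomplete second alkylation is a lesser concern.
- *Fallback (from 13 back to 20):* No α-keto stereocentre is exposed to carbonate. Double Mitsunobu etherification of 13 with ethyl (S)-lactate 14 (PPh3, diisopropyl azodicarboxylate, THF) proceeds with inversion to the bis[(R)-aryloxypropanoate] F6. Aminolysis with MeNH(OMe)·HCl and i-PrMgCl gives the bis-Weinreb amide F7. Addition of Grignard reagent 17 returns to 20.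

**Step 12.**
- *Risk:* Felkin–Anh selectivity may erode, for instance through hydrogen-bonded or partly chelated transition states in methanol. This counts twice because two centres are formed.
- *Fallback (from 20 to 21):* Substrate control is replaced by catalyst control. Noyori-type asymmetric transfer hydrogenation of 20 with RuCl(p-cymene)[(S,S)-TsDPEN] in the acidic HCO2H/Et3N azeotrope should deliver hydride to the same face of each aryl ketone as the Felkin–Anh course (matched case). This leads directly to 21 and makes no new compound (F0).

## Further compounds

F1 | step 2 | 4-[(1S,2R)-1-hydroxy-2-methylbut-3-en-1-yl]-2-methoxyphenyl 4-methylbenzenesulfonate | O[C@H](c1ccc(OS(=O)(=O)c2ccc(C)cc2)c(OC)c1)[C@H](C)C=C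
F2 | step 2 | 4-[(1S,2R)-1,4-dihydroxy-2-methylbutyl]-2-methoxyphenyl 4-methylbenzenesulfonate | O[C@H](c1ccc(OS(=O)(=O)c2ccc(C)cc2)c(OC)c1)[C@H](C)CCO
F3 | step 2 | (4R,5S)-5-[3-methoxy-4-(tosyloxy)phenyl]-4-methyldihydrofuran-2(3H)-one | O=C1O[C@H](c2ccc(OS(=O)(=O)c3ccc(C)cc3)c(OC)c2)[C@H](C)C1
F4 | step 6 | (3R,4R,5S)-2-[4-(tert-butyldimethylsilyloxy)-3-methoxyphenyl]-5-[3-methoxy-4-(tosyloxy)phenyl]-3,4-dimethyloxolan-2-ol | COc1cc(C2(O)O[C@H](c3ccc(OS(=O)(=O)c4ccc(C)cc4)c(OC)c3)[C@H](C)[C@H]2C)ccc1O[Si](C)(C)C(C)(C)C
F5 | step 7 | 4-[(2S,3R,4R,5S)-5-(4-hydroxy-3-methoxyphenyl)-3,4-dimethyloxolan-2-yl]-2-methoxyphenyl 4-methylbenzenesulfonate | COc1cc([C@H]2O[C@H](c3ccc(OS(=O)(=O)c4ccc(C)cc4)c(OC)c3)[C@H](C)[C@H]2C)ccc1O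
F6 | step 11 | diethyl (2R,2'R)-2,2'-{[(2S,3R,4R,5S)-3,4-dimethyloxolane-2,5-diyl]bis[(2-methoxy-4,1-phenylene)oxy]}dipropanoate | CCOC(=O)[C@@H](C)Oc1ccc([C@H]2O[C@H](c3ccc(O[C@H](C)C(=O)OCC)c(OC)c3)[C@H](C)[C@H]2C)cc1OC
F7 | step 11 | (2R,2'R)-2,2'-{[(2S,3R,4R,5S)-3,4-dimethyloxolane-2,5-diyl]bis[(2-methoxy-4,1-phenylene)oxy]}bis(N-methoxy-N-methylpropanamide) | CON(C)C(=O)[C@@H](C)Oc1ccc([C@H]2O[C@H](c3ccc(O[C@H](C)C(=O)N(C)OC)c(OC)c3)[C@H](C)[C@H]2C)cc1OC
F0 | step 12 | none | none
A1 | alternative 1 | manassantin A bis(tert-butyldimethylsilyl) ether | COc1ccc([C@@H](O[Si](C)(C)C(C)(C)C)[C@@H](C)Oc2ccc([C@H]3O[C@H](c4ccc(O[C@H](C)[C@H](O[Si](C)(C)C(C)(C)C)c5ccc(OC)c(OC)c5)c(OC)c4)[C@H](C)[C@H]3C)cc2OC)cc1OC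
A2 | alternative 1 | (3R,4R)-3,4-dimethyl-2,5-bis(phenylsulfonyl)oxolane (C2 and C5 undefined) | O=S(=O)(c1ccccc1)C1OC(S(=O)(=O)c2ccccc2)[C@H](C)[C@H]1C
A3 | alternative 1 | (4-{[(1R,2R)-1-(tert-butyldimethylsilyloxy)-1-(3,4-dimethoxyphenyl)propan-2-yl]oxy}-3-methoxyphenyl)zinc bromide | Br[Zn]c1ccc(O[C@H](C)[C@H](O[Si](C)(C)C(C)(C)C)c2ccc(OC)c(OC)c2)c(OC)c1
A4 | alternative 1 | (2R,3R)-2,3-dimethylbutanedial | O=C[C@H](C)[C@@H](C)C=O
A5 | alternative 2 | manassantin A diacetate | COc1ccc([C@@H](OC(C)=O)[C@@H](C)Oc2ccc([C@H]3O[C@H](c4ccc(O[C@H](C)[C@H](OC(C)=O)c5ccc(OC)c(OC)c5)c(OC)c4)[C@H](C)[C@H]3C)cc2OC)cc1OC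
A6 | alternative 2 | (1R,2R)-1-(3,4-dimethoxyphenyl)-2-{2-methoxy-4-[(E)-prop-1-en-1-yl]phenoxy}propyl acetate | C/C=C/c1ccc(O[C@H](C)[C@H](OC(C)=O)c2ccc(OC)c(OC)c2)c(OC)c1
A7 | alternative 3 | (4R,5S)-2-[4-(benzyloxy)-3-methoxyphenyl]-5-[3-methoxy-4-(tosyloxy)phenyl]-3,4-dimethyl-4,5-dihydrofuran (4,5-cis) | CC1=C(c2ccc(OCc3ccccc3)c(OC)c2)O[C@H](c4ccc(OS(=O)(=O)c5ccc(C)cc5)c(OC)c4)[C@@H]1C
A8 | alternative 3 | [4-(benzyloxy)-3-methoxyphenyl]{1,2-dimethyl-3-[3-methoxy-4-(tosyloxy)phenyl]cyclopropyl}methanone (C2 methyl and C3 aryl trans, acyl-bearing carbon undefined) | CC1(C(=O)c2ccc(OCc3ccccc3)c(OC)c2)[C@@H](c2ccc(OS(=O)(=O)c3ccc(C)cc3)c(OC)c2)[C@@H]1C
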